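Readings and results are simulated with constants of no real substance; scatter was added.

Qi gains from the feed of Dx and loses by its own fading, so I compare the two per hour: the peak comes where the falling gain meets the loss.

| flask | Dx | Ju | remark | time |
|---|---|---|---|---|
| Sunday's | 0.13 M (fed, over 2.5 h) | 4 mM | run made earlier; the fed solution adds 1.0 times the starting volume |  |
| Tuesday's | 0.30 M (fed, over 2.5 h) | 4 mM | run made earlier; the fed solution adds 1.0 times the starting volume |  |
| Saturday's | 0.20 M (fed, over 2.5 h) | 8 mM | run made earlier; the fed solution adds 1.0 times the starting volume |  |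
| flask | 0.20 M (fed, over 2.5 h) | 4.00 mM | the fed solution adds 1.0 times the starting volume | 20 h |

| run | time / h | Qi / % | Gu / % |
|---|---|---|---|
| Sunday's | 0.833 | 7 | 7 |
| Sunday's | 1.50 | 14 | 20 |
| Sunday's | 4.00 | 21 | 58 |
| Sunday's | 8.00 | 10 | 65 |
| Sunday's | 20.0 | 2 | 60 |
| Tuesday's | 0.833 | 5 | 11 |
| Tuesday's | 1.50 | 12 | 23 |
| Tuesday's | 4.00 | 26 | 56 |
| Tuesday's | 8.00 | 13 | 67 |
| Tuesday's | 20.0 | 4 | 61 |
| Saturday's | 0.833 | 7 | 9 |
| Saturday's | 1.50 | 15 | 23 |
| Saturday's | 4.00 | 23 | 56 |
| Saturday's | 8.00 | 11 | 67 |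
| Saturday's | 20.0 | 5 | 57 |

(readings scatter by 1.5 percentage points)

* the moment within 20 h at which there is most Qi
* the amount of Qi, in percent of the Dx charged, at that time
* the first time at which Qi reaches 17%, in the same percent

- every charge counts on the volume at the start, and the solution that is fed holds the whole dose
- percentages count the whole charge, also what has not yet gone in

Averaged over the three runs, Qi reads 23.3% at 4.00 h and 3.67% at 20.0 h. That gives 0.116 h⁻¹, the fading constant k: the pseudo-first-order share of Qi lost per hour once the feed is over. Early climb plus fading gives a gain of 0.122 h⁻¹ of the charge.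

Turned round, a peak before the feed ends would need k near 0.524 h⁻¹. With the k I read, gain and loss balance during the feed at 105% Qi, higher than the 23.3% read. So I put the peak after 2.5 h.

After the feed I let the gain fade. At 1.50 h the readings fall 24.3% short of what has gone in. I take that shortfall as material still on its way to Qi and Gu, in whatever form, and the feed rate over it gives a clearing rate of 1.64 h⁻¹, which is my own rough estimate for the fading of the gain and not a rate of Dx itself. Starting from 23.3%, gain meets loss at 3.42 h, where k carried back gives 25.0%. Going round once more, my reckoning is 3.37 h and 25.1%.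

The forecast says 3.2 h, 25.5% and 1.75 h, on the ground that “Qi peaks when formation equals decay”; my peak lies later than its peak.

The flask peaks at 3.01 h with 24.6%, and passes the level at 1.91 h, so the forecast holds.

    Dx ⇌ Qi (K = 44.0, k = 3.25 × 10⁻⁴ s⁻¹)
    Dx → Ty (k = 3.25 × 10⁻⁴ s⁻¹)
    Ty → Gu (k = 0.00415 s⁻¹)
    Qi ⇌ Zu (K = 0.550, k = 0.00298 s⁻¹)
    Zu → Ty (k = 1.03 × 10⁻⁴ s⁻¹)
    Ju + Qi → Ju.Qi (k = 0.00394 M⁻¹ s⁻¹)
    2 Dx → Qo (k = 2.56 × 10⁻⁴ M⁻¹ s⁻¹)
    Gu ⇌ Xi (K = 5.00, k = 8.36 × 10⁻⁶ s⁻¹)

At that peak 13.2% of Zu stands beside Qi in the flask, and the two relax into each other with a half-life of 1.38 min, shorter than 20 h. From the flask's 9.65% of Qi at 10.0 h, k gives 3.03% at 20.0 h, where the flask holds 2.38%. Carried on to the neighbour read at 2.0 d, k gives 0.0934%, and that neighbour holds 0.0480%.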